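## Analysis of the target

Compound 31 is a 2-acetoxy-3,4-dihydro-2H-pyran (ring A: O, C1, C2, C3, C4, C5). It is fused along C3–C4 to a δ-lactone (ring B: C3, C4, C6, O, C8, C7), so the enol-ether bond C4=C5 of ring A is exocyclic to ring B.

It has four stereocentres: C1 (R), C2 (R), C3 (S) and C6 (S). Around ring A the C1 acetoxy group, the C2 alkenyl group and the C3–C7 bond alternate faces (all trans). H3 lies on the same face of ring B as the C6 side chain.

C2 carries a 6-oxohept-1-en-2-yl group. C6 carries an (E)-4-acetoxy-3-methylbut-2-enyl group, which is skipped with respect to C4.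

The labile sites are:
- the anomeric acetate and the enol ether;
- the C6–O bond, which is allylic to the enol ether and β to a masked aldehyde, so base can expel the carboxylate;
- the methylidene group β,γ to C1, which can move into conjugation once C1 is a free aldehyde;
- the allylic acetate and the methyl ketone.

The synthesis is hard for two reasons. C2 and C3 sit between three sp2 carbons. Five oxygenated termini (C1, C5, C8, the side-chain CH2O and the ketone) must end at four different oxidation or acylation states.

The strategy rests on the array O–C6–C4=C5–O–C1. Read backwards, this is a C8 carboxylate added to the β-carbon C6 of a 2-substituted enal (C5=O, C4=C6), whose enolate oxygen has been caught by the C1 aldehyde. Both rings therefore contain only C–O bonds that unzip to one acyclic chain.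

## Retrosynthetic reasoning

**31 ⇒ 30 ⇒ 29.** The acetyl group, O–C1 and O–C6 are cut. These are the only ring bonds whose carbon ends become ordinary electrophiles (an aldehyde and an enal β-carbon) in the open form. Cutting C–C bonds of the bicycle would leave the labile acylal and enol ether to be carried through further chemistry. The gain is two rings and two stereocentres (C6, C1) with nothing left to do afterwards. In the forward direction, the carboxylate must add to one face of C6, the enolate oxygen must be captured by C1, and lactol 30 must be acetylated.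

**29 ⇒ 28 ⇒ 27.** The acid and the C1 aldehyde are unmasked last.
- C8 is carried as a silylethyl ester, because a free acid next to a C1 or C5 hydroxyl would lactonise.
- C1 is carried as a triethylsilyl ether that is oxidised directly. A free C1 hydroxyl beside the C5 enal would close to a lactol and be over-oxidised to a lactone.
- The α-alkenyl aldehyde at C1 is the most fragile group of the route, so it exists for two steps only.

**27 ⇒ 26 ⇒ 25.** No skeletal bond is cut here. The (E)-enal is traced to the (Z)-allylic alcohol 25 through the (Z)-enal 26. The sigmatropic step below inevitably places the side chain cis to C5. The geometry is therefore corrected by equilibration of the enal, at a stage with no free hydroxyl, acid or second aldehyde present.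

**25 ⇒ 21.** These are redox and protecting-group changes at C8 and C5. C8 must reach the ester level before C5 becomes an aldehyde, because a C8 hydroxyl would form a lactol with C5. Two benzyl-type ethers of graded oxidation potential, both inert to the silyl ether at C1, give this order.

**21 ⇒ 17.** The C1 acid and the side-chain ester are reduced together and the ketal is removed. The two primary alcohols are then told apart by steric bias. The unhindered allylic one becomes the acetate of the target, and the branched one becomes the silyl ether.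

**17 ⇒ 14 (C2–C3).** This is the central C–C bond, and 17 is a γ,δ-unsaturated acid, which is the Ireland–Claisen retron. The cut removes both adjacent stereocentres at once and hands their control to one carbinol centre (C6), one alkene geometry (C3=C4) and one enolate geometry. It also forms the skipped diene under neutral thermal conditions, avoiding a β,γ-unsaturated aldehyde. Cutting C3–C7 or C3–C4 instead would leave C2 to be made separately.

**14 ⇒ 13 + 4 (ester C–O).** This is a plain acylation that joins the two halves.

**13 ⇒ 10 + 12 (C6–CH2).** A vinylogous aldol disconnection delivers the C6 carbinol, the CH2 spacer and the (E)-trisubstituted enoate in one catalytic step. A pentose-derived C6 carbinol was also considered. It would need a ketone olefination between two α-alkoxy carbons, of unpredictable geometry, and several extra protecting-group steps.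

**10 ⇒ 7 + 9 (C3=C4); 7 ⇒ 6 ⇒ 5; 9 ⇒ 8.** Cross metathesis gives the thermodynamically preferred (E)-enal. That is exactly the geometry the rearrangement needs (C7 cis to C5, trans to C6), and it allows different ethers at C5 and C8.

**4 ⇒ 3 ⇒ 1 + 2.** The bond between the allylic CH2 and the ketal chain is cut. The dianion of 1 is a symmetric 2-substituted allyl anion, so one alkylation gives the whole C1–C2–methylidene–ketone arm.

## Alternatives that were turned down

**Alternative 1:**
- *Disconnection.* The cut is at C2–C(alkenyl). Ring A is kept and traced to a prochiral 4H-pyran bearing only the C7–C8 arm at C3.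
- *Forward key step.* A chiral dirhodium tetracarboxylate (Rh2L4) decomposes an α-alkyl-α-diazo ester. The carbenoid adds to one of the two enantiotopic enol-ether bonds, anti to the arm, to give the 2-oxabicyclo[4.1.0]hept-3-ene A1. A later cyclopropylcarbinyl fragmentation would break the temporary C1–C bond and turn the quaternary carbon into the methylidene carbon.
- *For.* One catalytic step sets C1, C2 and C3 from an achiral ring. On this point it is stronger than the chosen route, which needs a catalytic aldol and a sigmatropic relay for C2 and C3.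
- *Against.* Carbenoids with β-hydrogens collapse by 1,2-hydride shift. Group and face selectivity must be read at once from a remote ester. The ester on the quaternary carbon must be reduced and activated before the unzip. A1 still lacks C6, its side chain, ring B and the C6 centre, and all of these would have to be built at C4 of an acid-labile enol ether.
- *Comparison.* The chosen plan closes both rings last, with no step after the key step. In this alternative the hard part begins after the key step.

**Alternative 2:**
- *Disconnection.* C2–C(alkenyl) and C3–C7 are cut on a pyran-3-one made by Achmatowicz ring expansion of a furan carbinol.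
- *Forward key step.* An alkenylcopper reagent adds to C2 anti to the C1 silyloxy group, and the enolate is alkylated at C3 by a bromoacetate, giving the all-trans ketone A2.
- *For.* The materials are cheap, every reaction type is well known, and the trans–trans relay matches ring A exactly. In reliability of the key step it is clearly stronger than the chosen strategy.
- *Against.* All chirality hangs on a configurationally labile acetal centre that must first be resolved. A hindered 1,1-disubstituted alkenylcopper addition followed by alkylation next to the new branch invites proton transfer. The C4 ketone must then become an sp2 carbon bearing C6 with the double bond towards C5. That requires enolisation away from C3, activation, one-carbon homologation, a stereocontrolled addition at C6 and lactonisation.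
- *Comparison.* No ring closes in the key step and C6 needs separate control, so the sequence after A2 is long. The chosen route obtains C6 from C3 at no extra cost.

**Alternative 3:**
- *Disconnection.* The bond from C6 to its side-chain CH2 and O–C8 are cut. The core is traced to genipin A4, whose cyclopentene is cleaved to give the C7–C8 arm and a ketone at the future methylidene carbon.
- *Forward key step.* The C6 aldehyde on C4 is allylated with an allylboron reagent under a chiral phosphoric acid. The new alkoxide closes on the C8 ester to give A3.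
- *For.* Ring A and C3 come from the chiral pool with the right configuration, and allylboration followed by lactonisation is known chemistry. In step count to the bicyclic core and in certainty it is stronger than the chosen plan.
- *Against.* A4 is cis-fused, so C2 (and with it C1) has the wrong configuration and must be epimerised next to the liberated ketone. The aldehyde is a vinylogous formate of low electrophilicity. After A3 several operations remain on the complete, labile bicycle: elaborating the allyl group to the (E)-trisubstituted allylic acetate, which is a geometry problem; exchanging the anomeric silyl ether for acetate; and removing the ketal with acid.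
- *Comparison.* The chosen strategy ends at the target itself, keeps the acylal and enol ether out of every earlier step, and derives C6 from substrate control.

Key step: step 21

Assumption: lactol 30 is drawn without configuration at C1 because its anomers interconvert, and silyl dienolate 12 is used as its geometric mixture, which has no bearing on the outcome.

## Route

Step 1
Reactants: 1 3-methylbut-3-en-1-ol; 2 2-(2-bromoethyl)-2-methyl-1,3-dioxolane
Product: 3 3-methylidene-6-(2-methyl-1,3-dioxolan-2-yl)hexan-1-ol
Conditions: 1, n-BuLi (2.1 equiv), TMEDA, Et2O/hexane, 0 °C to rt; then 2, THF, −78 °C to rt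
Reagents that add atoms: none
Why: Alkoxide-directed allylic lithiation gives the dianion of 1, and its allyl-lithium carbon is alkylated by the primary bromide (SN2). The 2-substituted allyl anion has two identical CH2 termini, so only one product can form.

Step 2
Reactants: 3 3-methylidene-6-(2-methyl-1,3-dioxolan-2-yl)hexan-1-ol
Product: 4 3-methylidene-6-(2-methyl-1,3-dioxolan-2-yl)hexanoic acid
Conditions: TEMPO (20 mol %), PhI(OAc)2 (2.5 equiv), NaHCO3, MeCN/H2O, 0 °C to rt
Reagents that add atoms: water, O
Why: Oxoammonium (TEMPO) oxidation proceeds through the aldehyde hydrate to the acid. The buffered, chlorine-free medium should spare the ketal and keep the alkene in the β,γ-position.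

Step 3
Reactants: 5 2-methylidenepropane-1,3-diol
Product: 6 2-{[(4-methoxybenzyl)oxy]methyl}prop-2-en-1-ol
Conditions: 5 (excess), NaH (1 equiv), 4-methoxybenzyl chloride (1 equiv), Bu4NI (cat.), THF/DMF, 0 °C to rt
Reagents that add atoms: 4-methoxybenzyl chloride, COc1ccc(CCl)cc1
Why: Williamson mono-etherification of a symmetric diol, with excess diol to suppress the bis-ether.

Step 4
Reactants: 6 2-{[(4-methoxybenzyl)oxy]methyl}prop-2-en-1-ol
Product: 7 2-{[(4-methoxybenzyl)oxy]methyl}prop-2-enal
Conditions: MnO2 (15 equiv), CH2Cl2, rt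
Reagents that add atoms: none
Why: Selective allylic alcohol oxidation with MnO2, which stops at the aldehyde.

Step 5
Reactants: 8 but-3-en-1-ol
Product: 9 4-[(but-3-en-1-yloxy)methyl]-1,2-dimethoxybenzene
Conditions: NaH, 3,4-dimethoxybenzyl chloride, Bu4NI (cat.), DMF, 0 °C to rt
Reagents that add atoms: 3,4-dimethoxybenzyl chloride, COc1ccc(CCl)cc1OC
Why: Williamson ether synthesis. The more electron-rich benzyl ether is placed at C8 so that it can later be cleaved before the one at C5.

Step 6
Reactants: 7 2-{[(4-methoxybenzyl)oxy]methyl}prop-2-enal; 9 4-[(but-3-en-1-yloxy)methyl]-1,2-dimethoxybenzene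
Product: 10 (E)-5-[(3,4-dimethoxybenzyl)oxy]-2-{[(4-methoxybenzyl)oxy]methyl}pent-2-enal
Conditions: 7 (2.5 equiv), second-generation Hoveyda–Grubbs catalyst RuCl2(H2IMes)(=CH-C6H4-2-O-i-Pr) (5 mol %), CH2Cl2, 40 °C
Reagents that add atoms: none
Why: Cross metathesis of a terminal alkene with a 2-substituted acrolein, as known for methacrolein. The reversible process should deliver the more stable (E)-enal (CHO trans to C7), which fixes the C3=C4 geometry needed in step 10.

Step 7
Reactants: 11 ethyl (E)-2-methylbut-2-enoate
Product: 12 tert-butyl[(1-ethoxy-2-methylbuta-1,3-dien-1-yl)oxy]dimethylsilane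
Conditions: LiN(i-Pr)2 (LDA, commercial solution), THF/DMPU, −78 °C; TBSCl
Reagents that add atoms: tert-butyldimethylsilyl chloride, CC(C)(C)[Si](C)(C)Cl
Why: Kinetic γ-deprotonation of the enoate followed by O-silylation of the dienolate gives the silyl dienol ether.

Step 8
Reactants: 10 (E)-5-[(3,4-dimethoxybenzyl)oxy]-2-{[(4-methoxybenzyl)oxy]methyl}pent-2-enal; 12 tert-butyl[(1-ethoxy-2-methylbuta-1,3-dien-1-yl)oxy]dimethylsilane
Product: 13 ethyl (2E,5S,6E)-9-[(3,4-dimethoxybenzyl)oxy]-5-hydroxy-6-{[(4-methoxybenzyl)oxy]methyl}-2-methylnona-2,6-dienoate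
Conditions: SiCl4 (1.1 equiv), chiral binaphthyldiamine-derived bisphosphoramide (5 mol %), i-Pr2NEt (10 mol %), CH2Cl2, −78 °C; sat. aq. NaHCO3
Reagents that add atoms: none
Why: Catalytic enantioselective vinylogous Mukaiyama aldol reaction (Lewis-base-activated SiCl4), which works best with conjugated aldehydes and reacts at the γ-carbon to give the (E)-enoate. The C6 carbinol (position 5 of 13) is set by the catalyst, using the antipode that directs the dienolate to the Si face and so gives S.

Step 9
Reactants: 13 ethyl (2E,5S,6E)-9-[(3,4-dimethoxybenzyl)oxy]-5-hydroxy-6-{[(4-methoxybenzyl)oxy]methyl}-2-methylnona-2,6-dienoate; 4 3-methylidene-6-(2-methyl-1,3-dioxolan-2-yl)hexanoic acid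
Product: 14 ethyl (2E,5S,6E)-9-[(3,4-dimethoxybenzyl)oxy]-6-{[(4-methoxybenzyl)oxy]methyl}-2-methyl-5-{[3-methylidene-6-(2-methyl-1,3-dioxolan-2-yl)hexanoyl]oxy}nona-2,6-dienoate
Conditions: EDC·HCl (1.5 equiv), DMAP (0.1 equiv), CH2Cl2, 0 °C
Reagents that add atoms: none
Why: Steglich-type esterification. Low temperature and little DMAP limit migration of the β,γ-alkene of 4, and the carbinol centre is not touched.

Step 10
Reactants: 14 ethyl (2E,5S,6E)-9-[(3,4-dimethoxybenzyl)oxy]-6-{[(4-methoxybenzyl)oxy]methyl}-2-methyl-5-{[3-methylidene-6-(2-methyl-1,3-dioxolan-2-yl)hexanoyl]oxy}nona-2,6-dienoate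
Product: 17 (2R,3S,4Z,7E)-3-{2-[(3,4-dimethoxybenzyl)oxy]ethyl}-9-ethoxy-4-{[(4-methoxybenzyl)oxy]methyl}-8-methyl-2-[5-(2-methyl-1,3-dioxolan-2-yl)pent-1-en-2-yl]-9-oxonona-4,7-dienoic acid, via silyl ketene acetal 15 (not isolated), via trimethylsilyl ester 16 (not isolated)
Conditions: TMSCl/Et3N (3 equiv, premixed), then KN(SiMe3)2 (KHMDS, 1.15 equiv), THF, −78 °C; warm to rt, 12 h; 5% aq. citric acid
Reagents that add atoms: none
Why: Ireland–Claisen rearrangement of a dienolate, the type used for α-isopropenyl γ,δ-unsaturated acids. The amide base removes only the doubly activated C2–H, and the conjugated enolate adopts the geometry with the alkenyl group cis to the metal-bound oxygen, as arylacetates do. In the chair transition state the C6 side chain, C7 and the alkenyl group are all equatorial, so 6S passes to 2R,3S and the new C4=C6 bond has the side chain trans to C3.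

Step 11
Reactants: 17 (2R,3S,4Z,7E)-3-{2-[(3,4-dimethoxybenzyl)oxy]ethyl}-9-ethoxy-4-{[(4-methoxybenzyl)oxy]methyl}-8-methyl-2-[5-(2-methyl-1,3-dioxolan-2-yl)pent-1-en-2-yl]-9-oxonona-4,7-dienoic acid
Product: 19 (2R,3S,4Z,7E)-3-{2-[(3,4-dimethoxybenzyl)oxy]ethyl}-4-{[(4-methoxybenzyl)oxy]methyl}-8-methyl-2-(6-oxohept-1-en-2-yl)nona-4,7-diene-1,9-diol, via ketal diol 18 (not isolated)
Conditions: LiAlH4 (4 equiv), THF, 0 °C to rt; H2O quench; then 1 M HCl/THF, rt
Reagents that add atoms: water, O
Why: Hydride reduction takes the C1 acid and the enoate (1,2-mode) to the two primary alcohols while the ketal shields the ketone. The acidic work-up then hydrolyses the dioxolane, which no later step requires.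

Step 12
Reactants: 19 (2R,3S,4Z,7E)-3-{2-[(3,4-dimethoxybenzyl)oxy]ethyl}-4-{[(4-methoxybenzyl)oxy]methyl}-8-methyl-2-(6-oxohept-1-en-2-yl)nona-4,7-diene-1,9-diol
Product: 20 (2E,5Z,7S,8R)-7-{2-[(3,4-dimethoxybenzyl)oxy]ethyl}-9-hydroxy-6-{[(4-methoxybenzyl)oxy]methyl}-2-methyl-8-(6-oxohept-1-en-2-yl)nona-2,5-dien-1-yl acetate
Conditions: vinyl acetate (5 equiv), immobilised Candida antarctica lipase B, MTBE, 30 °C
Reagents that add atoms: vinyl acetate, C=COC(C)=O
Why: Lipase-catalysed regioselective transesterification. The slim allylic alcohol should fit the enzyme pocket, whereas the C1 alcohol, flanked by two branched carbons, should react far more slowly.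

Step 13
Reactants: 20 (2E,5Z,7S,8R)-7-{2-[(3,4-dimethoxybenzyl)oxy]ethyl}-9-hydroxy-6-{[(4-methoxybenzyl)oxy]methyl}-2-methyl-8-(6-oxohept-1-en-2-yl)nona-2,5-dien-1-yl acetate
Product: 21 (2E,5Z,7S,8R)-7-{2-[(3,4-dimethoxybenzyl)oxy]ethyl}-6-{[(4-methoxybenzyl)oxy]methyl}-2-methyl-8-(6-oxohept-1-en-2-yl)-9-[(triethylsilyl)oxy]nona-2,5-dien-1-yl acetate
Conditions: TESCl, imidazole, CH2Cl2, 0 °C
Reagents that add atoms: chlorotriethylsilane, CC[Si](Cl)(CC)CC
Why: Standard silylation. The triethylsilyl ether is chosen because it can later be oxidised to the aldehyde without release of the free alcohol.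

Step 14
Reactants: 21 (2E,5Z,7S,8R)-7-{2-[(3,4-dimethoxybenzyl)oxy]ethyl}-6-{[(4-methoxybenzyl)oxy]methyl}-2-methyl-8-(6-oxohept-1-en-2-yl)-9-[(triethylsilyl)oxy]nona-2,5-dien-1-yl acetate
Product: 22 (2E,5Z,7S,8R)-7-(2-hydroxyethyl)-6-{[(4-methoxybenzyl)oxy]methyl}-2-methyl-8-(6-oxohept-1-en-2-yl)-9-[(triethylsilyl)oxy]nona-2,5-dien-1-yl acetate
Conditions: DDQ (1.1 equiv), CH2Cl2/pH 7 buffer, 0 °C
Reagents that add atoms: none
Why: Oxidative benzyl ether cleavage. The 3,4-dimethoxybenzyl ether has the lower oxidation potential and is removed ahead of the 4-methoxybenzyl ether, and the buffered medium spares the silyl ether.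

Step 15
Reactants: 22 (2E,5Z,7S,8R)-7-(2-hydroxyethyl)-6-{[(4-methoxybenzyl)oxy]methyl}-2-methyl-8-(6-oxohept-1-en-2-yl)-9-[(triethylsilyl)oxy]nona-2,5-dien-1-yl acetate
Product: 23 (3S,4Z,7E)-9-acetoxy-4-{[(4-methoxybenzyl)oxy]methyl}-8-methyl-3-{(2R)-3-methylidene-7-oxo-1-[(triethylsilyl)oxy]octan-2-yl}nona-4,7-dienoic acid
Conditions: TEMPO (20 mol %), PhI(OAc)2 (2.5 equiv), NaHCO3, MeCN/H2O, 0 °C to rt
Reagents that add atoms: water, O
Why: TEMPO-mediated oxidation of the only free primary alcohol to the acid. No chlorine species is present that could attack the four alkenes.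

Step 16
Reactants: 23 (3S,4Z,7E)-9-acetoxy-4-{[(4-methoxybenzyl)oxy]methyl}-8-methyl-3-{(2R)-3-methylidene-7-oxo-1-[(triethylsilyl)oxy]octan-2-yl}nona-4,7-dienoic acid
Product: 24 2-(trimethylsilyl)ethyl (3S,4Z,7E)-9-acetoxy-4-{[(4-methoxybenzyl)oxy]methyl}-8-methyl-3-{(2R)-3-methylidene-7-oxo-1-[(triethylsilyl)oxy]octan-2-yl}nona-4,7-dienoate
Conditions: 2-(trimethylsilyl)ethanol, EDC·HCl, DMAP (cat.), CH2Cl2, 0 °C to rt
Reagents that add atoms: 2-(trimethylsilyl)ethanol, C[Si](C)(C)CCO
Why: Steglich esterification. This ester prevents lactonisation onto C5–OH and is later cleaved by fluoride without acid, hydroxide or a metal that would ionise the allylic acetate.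

Step 17
Reactants: 24 2-(trimethylsilyl)ethyl (3S,4Z,7E)-9-acetoxy-4-{[(4-methoxybenzyl)oxy]methyl}-8-methyl-3-{(2R)-3-methylidene-7-oxo-1-[(triethylsilyl)oxy]octan-2-yl}nona-4,7-dienoate
Product: 25 2-(trimethylsilyl)ethyl (3S,4Z,7E)-9-acetoxy-4-(hydroxymethyl)-8-methyl-3-{(2R)-3-methylidene-7-oxo-1-[(triethylsilyl)oxy]octan-2-yl}nona-4,7-dienoate
Conditions: DDQ (1.4 equiv), CH2Cl2/pH 7 buffer, rt
Reagents that add atoms: none
Why: Oxidative cleavage of the remaining 4-methoxybenzyl ether. The δ-hydroxy ester is taken on at once to forestall lactonisation.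

Step 18
Reactants: 25 2-(trimethylsilyl)ethyl (3S,4Z,7E)-9-acetoxy-4-(hydroxymethyl)-8-methyl-3-{(2R)-3-methylidene-7-oxo-1-[(triethylsilyl)oxy]octan-2-yl}nona-4,7-dienoate
Product: 27 2-(trimethylsilyl)ethyl (3S,4E,7E)-9-acetoxy-4-formyl-8-methyl-3-{(2R)-3-methylidene-7-oxo-1-[(triethylsilyl)oxy]octan-2-yl}nona-4,7-dienoate, via (Z)-enal 26 (not isolated)
Conditions: MnO2 (15 equiv), CH2Cl2, rt; filter; DMAP (20 mol %), CH2Cl2, rt
Reagents that add atoms: none
Why: Allylic oxidation is followed by nucleophile-catalysed E/Z equilibration of a Michael acceptor (addition at C6, rotation, elimination), which touches only the enal. 2-Alkyl-2-enals prefer the formyl group trans to the β-substituent, and no hydroxyl, acid or second aldehyde is present at this stage.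

Step 19
Reactants: 27 2-(trimethylsilyl)ethyl (3S,4E,7E)-9-acetoxy-4-formyl-8-methyl-3-{(2R)-3-methylidene-7-oxo-1-[(triethylsilyl)oxy]octan-2-yl}nona-4,7-dienoate
Product: 28 2-(trimethylsilyl)ethyl (3S,4E,7E)-9-acetoxy-4-formyl-8-methyl-3-[(2R)-3-methylidene-1,7-dioxooctan-2-yl]nona-4,7-dienoate
Conditions: (COCl)2 (4 equiv), DMSO (8 equiv), CH2Cl2, −78 to −40 °C; i-Pr2NEt, −78 to −20 °C; pH 7 buffer
Reagents that add atoms: none
Why: Swern oxidation applied directly to a primary triethylsilyl ether. The activated sulfoxide displaces the silyl group, so no free C1 alcohol can form a lactol with C5. A hindered base and a cold quench protect the C2 centre.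

Step 20
Reactants: 28 2-(trimethylsilyl)ethyl (3S,4E,7E)-9-acetoxy-4-formyl-8-methyl-3-[(2R)-3-methylidene-1,7-dioxooctan-2-yl]nona-4,7-dienoate
Product: 29 (3S,4E,7E)-9-acetoxy-4-formyl-8-methyl-3-[(2R)-3-methylidene-1,7-dioxooctan-2-yl]nona-4,7-dienoic acid (acyclic C8 acid with C1 aldehyde and (E)-C5 enal)
Conditions: tris(dimethylamino)sulfonium difluorotrimethylsilicate (TASF, 1.3 equiv), DMF, 0 °C; pH 5 NaH2PO4 buffer; used crude
Reagents that add atoms: none
Why: Fluoride-induced fragmentation of the 2-(trimethylsilyl)ethyl ester to carboxylate, ethene and fluorosilane, using the least basic common fluoride source. Any partial ring closure is harmless, because all such forms belong to the equilibrium exploited in step 21.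

Step 21
Reactants: 29 (3S,4E,7E)-9-acetoxy-4-formyl-8-methyl-3-[(2R)-3-methylidene-1,7-dioxooctan-2-yl]nona-4,7-dienoic acid
Product: 31 CNP0120157.1 (ring A 2-acetoxydihydropyran fused to ring B δ-lactone; C1 R C2 R C3 S C6 S), via lactol 30 (not isolated)
Conditions: Bu4NOAc (0.3 equiv), MeCN, 0 °C to rt; then Ac2O (3 equiv), pyridine (4 equiv), DMAP (5 mol %), 0 °C
Reagents that add atoms: acetic anhydride, CC(=O)OC(C)=O
Why: Proposed new method: the acetate buffer turns 29 into its carboxylate, which adds to the enal β-carbon C6 (oxa-Michael); the resulting C4=C5 enolate attacks the C1 aldehyde through oxygen, proton transfer gives lactol 30, and acetylation removes 30 from an otherwise fully reversible manifold. The closest known reaction types are intramolecular oxa-Michael lactonisations of acids onto enones and the acetylative closure of 1,5-dialdehydes to 2-acetoxy-3,4-dihydro-2H-pyrans; their coupling in one anionic relay is not known. Ring B closes 6-endo-trig, not exo, because the tether sits on the α-carbon C4 and both alkene carbons end up in the ring, and ring A closes 6-exo-trig at the C1 carbonyl (enolendo with respect to C4=C5). C6 is controlled by allylic 1,3-strain: on the (E)-enal the side-chain CH2 is cis to C3, so H3 eclipses C4=C6, the C7–C8 arm stands over one face and the C2 arm over the other, and delivery from the C7 face of the 3S centre gives 6S. C1 is set under equilibration, since the anomers of 30 interconvert faster than they are acylated, and the acetate should end trans to the C2 chain, as favoured sterically and by the anomeric effect. The step needs the carboxylate to be the strongest base present, which the acetate/acetic acid couple secures, so that C2–H (α to C1 and allylic) and the doubly allylic CH2 next to C6 stay protonated. Acetic anhydride is added only after closure so that a mixed anhydride of 29 does not compete.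

## Compound list

1 | 3-methylbut-3-en-1-ol | C=C(C)CCO | starting material
2 | 2-(2-bromoethyl)-2-methyl-1,3-dioxolane | CC1(CCBr)OCCO1 | starting material
3 | 3-methylidene-6-(2-methyl-1,3-dioxolan-2-yl)hexan-1-ol | C=C(CCCC1(C)OCCO1)CCO | intermediate
4 | 3-methylidene-6-(2-methyl-1,3-dioxolan-2-yl)hexanoic acid | C=C(CCCC1(C)OCCO1)CC(=O)O | intermediate
5 | 2-methylidenepropane-1,3-diol | C=C(CO)CO | starting material
6 | 2-{[(4-methoxybenzyl)oxy]methyl}prop-2-en-1-ol | C=C(CO)COCc1ccc(OC)cc1 | intermediate
7 | 2-{[(4-methoxybenzyl)oxy]methyl}prop-2-enal | C=C(C=O)COCc1ccc(OC)cc1 | intermediate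
8 | but-3-en-1-ol | C=CCCO | starting material
9 | 4-[(but-3-en-1-yloxy)methyl]-1,2-dimethoxybenzene | C=CCCOCc1ccc(OC)c(OC)c1 | intermediate
10 | (E)-5-[(3,4-dimethoxybenzyl)oxy]-2-{[(4-methoxybenzyl)oxy]methyl}pent-2-enal | O=C/C(COCc1ccc(OC)cc1)=C/CCOCc1ccc(OC)c(OC)c1 | intermediate
11 | ethyl (E)-2-methylbut-2-enoate | C/C=C(\C)C(=O)OCC | starting material
12 | tert-butyl[(1-ethoxy-2-methylbuta-1,3-dien-1-yl)oxy]dimethylsilane | C=CC(C)=C(OCC)O[Si](C)(C)C(C)(C)C | intermediate
13 | ethyl (2E,5S,6E)-9-[(3,4-dimethoxybenzyl)oxy]-5-hydroxy-6-{[(4-methoxybenzyl)oxy]methyl}-2-methylnona-2,6-dienoate | CCOC(=O)/C(C)=C/C[C@H](O)/C(COCc1ccc(OC)cc1)=C/CCOCc1ccc(OC)c(OC)c1 | intermediate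
14 | ester of 13 with acid 4 (2E,5S,6E) | CCOC(=O)/C(C)=C/C[C@H](OC(=O)CC(=C)CCCC1(C)OCCO1)/C(COCc1ccc(OC)cc1)=C/CCOCc1ccc(OC)c(OC)c1 | intermediate
15 | (Z)-O-trimethylsilyl ketene acetal of 14 (alkenyl group cis to OSi) | CCOC(=O)/C(C)=C/C[C@H](O/C(O[Si](C)(C)C)=C/C(=C)CCCC1(C)OCCO1)/C(COCc1ccc(OC)cc1)=C/CCOCc1ccc(OC)c(OC)c1 | intermediate
16 | trimethylsilyl ester of 17 | C=C(CCCC1(C)OCCO1)[C@H](C(=O)O[Si](C)(C)C)[C@H](CCOCc1ccc(OC)c(OC)c1)/C(COCc1ccc(OC)cc1)=C/C/C=C(\C)C(=O)OCC | intermediate
17 | (2R,3S,4Z,7E)-3-{2-[(3,4-dimethoxybenzyl)oxy]ethyl}-9-ethoxy-4-{[(4-methoxybenzyl)oxy]methyl}-8-methyl-2-[5-(2-methyl-1,3-dioxolan-2-yl)pent-1-en-2-yl]-9-oxonona-4,7-dienoic acid | C=C(CCCC1(C)OCCO1)[C@H](C(=O)O)[C@H](CCOCc1ccc(OC)c(OC)c1)/C(COCc1ccc(OC)cc1)=C/C/C=C(\C)C(=O)OCC | intermediate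
18 | ketal diol (2R,3S,4Z,7E), C1 and side-chain CH2OH | C=C(CCCC1(C)OCCO1)[C@H](CO)[C@H](CCOCc1ccc(OC)c(OC)c1)/C(COCc1ccc(OC)cc1)=C/C/C=C(\C)CO | intermediate
19 | (2R,3S,4Z,7E)-3-{2-[(3,4-dimethoxybenzyl)oxy]ethyl}-4-{[(4-methoxybenzyl)oxy]methyl}-8-methyl-2-(6-oxohept-1-en-2-yl)nona-4,7-diene-1,9-diol | C=C(CCCC(C)=O)[C@H](CO)[C@H](CCOCc1ccc(OC)c(OC)c1)/C(COCc1ccc(OC)cc1)=C/C/C=C(\C)CO | intermediate
20 | side-chain monoacetate of 19 (2E,5Z,7S,8R) | C=C(CCCC(C)=O)[C@H](CO)[C@H](CCOCc1ccc(OC)c(OC)c1)/C(COCc1ccc(OC)cc1)=C/C/C=C(\C)COC(C)=O | intermediate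
21 | C1 triethylsilyl ether of 20 | C=C(CCCC(C)=O)[C@H](CO[Si](CC)(CC)CC)[C@H](CCOCc1ccc(OC)c(OC)c1)/C(COCc1ccc(OC)cc1)=C/C/C=C(\C)COC(C)=O | intermediate
22 | C8 alcohol (3,4-dimethoxybenzyl group removed) | C=C(CCCC(C)=O)[C@H](CO[Si](CC)(CC)CC)[C@H](CCO)/C(COCc1ccc(OC)cc1)=C/C/C=C(\C)COC(C)=O | intermediate
23 | C8 acid (3S,4Z,7E; 2R in the octanyl arm) | C=C(CCCC(C)=O)[C@H](CO[Si](CC)(CC)CC)[C@H](CC(=O)O)/C(COCc1ccc(OC)cc1)=C/C/C=C(\C)COC(C)=O | intermediate
24 | 2-(trimethylsilyl)ethyl ester of 23 | C=C(CCCC(C)=O)[C@H](CO[Si](CC)(CC)CC)[C@H](CC(=O)OCC[Si](C)(C)C)/C(COCc1ccc(OC)cc1)=C/C/C=C(\C)COC(C)=O | intermediate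
25 | (Z)-allylic alcohol (C5 CH2OH cis to the side chain) | C=C(CCCC(C)=O)[C@H](CO[Si](CC)(CC)CC)[C@H](CC(=O)OCC[Si](C)(C)C)/C(CO)=C/C/C=C(\C)COC(C)=O | intermediate
26 | (Z)-C5 enal | C=C(CCCC(C)=O)[C@H](CO[Si](CC)(CC)CC)[C@H](CC(=O)OCC[Si](C)(C)C)/C(C=O)=C/C/C=C(\C)COC(C)=O | intermediate
27 | (E)-C5 enal | C=C(CCCC(C)=O)[C@H](CO[Si](CC)(CC)CC)[C@H](CC(=O)OCC[Si](C)(C)C)/C(C=O)=C\C/C=C(\C)COC(C)=O | intermediate
28 | dialdehyde 2-(trimethylsilyl)ethyl ester | C=C(CCCC(C)=O)[C@H](C=O)[C@H](CC(=O)OCC[Si](C)(C)C)/C(C=O)=C\C/C=C(\C)COC(C)=O | intermediate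
29 | acyclic C8 acid with C1 aldehyde and (E)-C5 enal (key-step precursor) | C=C(CCCC(C)=O)[C@H](C=O)[C@H](CC(=O)O)/C(C=O)=C\C/C=C(\C)COC(C)=O | intermediate
30 | bicyclic lactol (C1 anomers) | C=C(CCCC(C)=O)[C@@H]1C(O)OC=C2[C@H](C/C=C(\C)COC(C)=O)OC(=O)C[C@H]21 | intermediate
31 | CNP0120157.1 | C=C(CCCC(C)=O)[C@@H]1[C@@H](OC(C)=O)OC=C2[C@H](C/C=C(\C)COC(C)=O)OC(=O)C[C@H]21 | target

## Step count and least certain steps

Total step count: 21. Longest linear sequence: 17 (steps 3, 4, 6, 8, 9, 10 and 11–21).

**Step 21 (key step).**
- *What may go wrong.* The equilibrium may rest on the open side, because loss of carboxylate from C6 is the microscopic reverse. The methylidene group may drift into conjugation with C1, with loss of the C2 centre. Acetic acid may be lost by vinylogous elimination after deprotonation of the doubly allylic CH2. Facial selectivity at C6 may be poor if addition becomes faster than conformational control.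
- *Fallback (known chemistry), from 27 to 31.* Copper-catalysed conjugate borylation (B2pin2, CuCl, NaOt-Bu, chiral bisphosphine, MeOH) gives the C6 pinacol boronate F1. NaBO3 oxidation with retention gives the (6S)-β-hydroxy aldehyde F2. Catalytic PPTS in benzene closes ring B by translactonisation to the lactone aldehyde F3. Direct Swern oxidation of the silyl ether gives the lactone dialdehyde F4. Acetylative closure of this enolisable 1,5-dialdehyde (Ac2O, NaOAc) gives 31. C6 is then set by the ligand and the two rings are closed separately.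

**Step 10.**
- *What may go wrong.* Deprotonation may compete at the CH2 next to C6 (γ to the enoate), followed by elimination of the acyloxy group. The enolate may add to the enoate before silylation. Incomplete enolate geometry control would erode the C2 configuration.
- *Fallback, from 14 to 17.* Soft enolisation with Bu2BOTf and i-Pr2NEt (CH2Cl2, −78 °C to rt) engages only the most acidic C–H. It gives the dibutylboron ketene acetal F5, which rearranges through the same chair and is hydrolysed to 17 on work-up.

**Step 8.**
- *What may go wrong.* The α-branched enal, which carries two Lewis-basic ethers, may react slowly, and face selectivity may be insufficient.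
- *Fallback, from 10 to 13.* Brown allylation with B-allyldiisopinocampheylborane gives the (S)-homoallylic alcohol F6. Cross metathesis with ethyl methacrylate, using the ruthenium catalyst of step 6, then gives 13.

**Step 18.**
- *What may go wrong.* Addition of the catalyst to a hindered β-carbon may be slow. The equilibrium may retain a sizeable share of the (Z)-enal, because the branched C3 is cis to the side chain in the (E)-isomer. Base-induced conjugation of the skipped diene is also possible.
- *Fallback, from 25 to 27.* The geometry is corrected at the alcohol level by a Mislow–Evans shuttle. PhSCl and Et3N convert 25, through its sulfenate, into the C6 allylic sulfoxide F7. P(OMe)3 in MeOH intercepts the sulfenate formed through the favoured transition state with the side chain trans to C5, giving the (E)-allylic alcohol F8. MnO2 then gives 27.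

**Step 20.**
- *What may go wrong.* Fluoride may cause enolisation of the C1 aldehyde (epimerisation or conjugation). An aldol reaction of the methyl ketone may occur, and material may decompose during isolation of the free acid.
- *Fallback, from 28 to 31.* The acid is not isolated. Fluoride cleavage in MeCN is used as the trigger of the cascade, and acetic anhydride with pyridine is added to the same flask. The carboxylate of 29 is then consumed as it forms, and no new compound is made (F0).

## Further compounds

F1 | step 21 | C6 pinacol boronate, β-boryl aldehyde (C4 unassigned) | C=C(CCCC(C)=O)[C@H](CO[Si](CC)(CC)CC)[C@H](CC(=O)OCC[Si](C)(C)C)C(C=O)[C@@H](B1OC(C)(C)C(C)(C)O1)C/C=C(\C)COC(C)=O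
F2 | step 21 | (6S)-β-hydroxy aldehyde (C4 unassigned) | C=C(CCCC(C)=O)[C@H](CO[Si](CC)(CC)CC)[C@H](CC(=O)OCC[Si](C)(C)C)C(C=O)[C@@H](O)C/C=C(\C)COC(C)=O
F3 | step 21 | ring B lactone aldehyde with C1 triethylsilyl ether | C=C(CCCC(C)=O)[C@H](CO[Si](CC)(CC)CC)[C@@H]1CC(=O)O[C@@H](C/C=C(\C)COC(C)=O)C1C=O
F4 | step 21 | ring B lactone dialdehyde | C=C(CCCC(C)=O)[C@H](C=O)[C@@H]1CC(=O)O[C@@H](C/C=C(\C)COC(C)=O)C1C=O
F5 | step 10 | dibutylboron ketene acetal of 14 | CCOC(=O)/C(C)=C/C[C@H](O/C(OB(CCCC)CCCC)=C/C(=C)CCCC1(C)OCCO1)/C(COCc1ccc(OC)cc1)=C/CCOCc1ccc(OC)c(OC)c1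
F6 | step 8 | (4S,5E)-8-[(3,4-dimethoxybenzyl)oxy]-5-{[(4-methoxybenzyl)oxy]methyl}octa-1,5-dien-4-ol | C=CC[C@H](O)/C(COCc1ccc(OC)cc1)=C/CCOCc1ccc(OC)c(OC)c1
F7 | step 18 | C6 allylic phenyl sulfoxide with C4=C5H2 (C6 and S unassigned) | C=C(CCCC(C)=O)[C@H](CO[Si](CC)(CC)CC)[C@H](CC(=O)OCC[Si](C)(C)C)C(=C)C(C/C=C(\C)COC(C)=O)S(=O)c1ccccc1
F8 | step 18 | (E)-allylic alcohol (C5 CH2OH trans to the side chain) | C=C(CCCC(C)=O)[C@H](CO[Si](CC)(CC)CC)[C@H](CC(=O)OCC[Si](C)(C)C)/C(CO)=C\C/C=C(\C)COC(C)=O
F0 | step 20 | none | none
A1 | alternative 1 | 2-oxabicyclo[4.1.0]hept-3-ene holding C1, C2, C3 and the side chain | COC(=O)C[C@@H]1C=CO[C@@H]2[C@H]1[C@@]2(CCCC3(C)OCCO3)C(=O)OCC[Si](C)(C)C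
A2 | alternative 2 | all-trans 2,3,4-trisubstituted tetrahydropyran-3-one (C4 ketone) | C=C(CCCC3(C)OCCO3)[C@@H]1[C@@H](O[Si](C)(C)C(C)(C)C)OCC(=O)[C@H]1CC(=O)OC
A3 | alternative 3 | bicyclic core with a C6 allyl group | C=C(CCCC3(C)OCCO3)[C@@H]1[C@@H](O[Si](C)(C)C(C)(C)C)OC=C2[C@H](CC=C)OC(=O)C[C@H]21
A4 | alternative 3 | genipin | COC(=O)C1=CO[C@H]([C@H]2[C@@H]1CC=C2CO)O
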